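Carbons are counted from the alkyne CH (C1) to the terminal methyl (C15); the oxolane oxygen links C6 and C9. The plan cuts ring bond C6–C7, flanked by the C7 carbinol and the C5–C4 arm. A ketyl formed at a C7 aldehyde attacks C6 of an E alkoxyacrylate on the C9 oxygen, so one operation closes the oxolane, sets C6 and C7 and leaves an ester for the enyne. The substrate is an acyclic aldehyde whose C8 to C12 segment, with the erythro oxygens at C9 and C10, derives from 2-deoxy-D-ribose; C10 bears a PMB ether and the pentenyl chain is already present.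

Key step: step 12

Assumption: the ketyl closure is taken to place the C7 hydroxyl trans to the C6 acetate arm, the usual sense for samarium ketyl additions to alkoxyacrylates; the C7 inversion in step 18 rests on this.

**Route**

Step 1
Reactants: 1 2-deoxy-D-ribose
Product: 2 2-deoxy-3,4-O-isopropylidene-D-erythro-pentopyranose (cis-fused acetonide lactol; anomer mixture)
Conditions: 2-methoxypropene, PPTS (cat.), EtOAc, 0 °C to rt
Reagents that add atoms: 2-methoxypropene, COC(C)=C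
Why: Acid-catalysed ketalisation of the cis-3,4-diol of the pyranose form (acetonide protection) leaves only the anomeric hydroxyl free and touches no stereocentre.

Step 2
Reactants: 3 1-phenyl-1H-tetrazole-5-thiol; 4 1-bromopropane
Product: 5 1-phenyl-5-(propylsulfanyl)-1H-tetrazole
Conditions: K2CO3, acetone, reflux
Reagents that add atoms: none
Why: The thiolate is alkylated at sulfur by the primary bromide (SN2 thioether synthesis).

Step 3
Reactants: 5 1-phenyl-5-(propylsulfanyl)-1H-tetrazole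
Product: 6 1-phenyl-5-(propylsulfonyl)-1H-tetrazole
Conditions: (NH4)6Mo7O24·4H2O (cat.), aq. H2O2, EtOH, 0 °C to rt
Reagents that add atoms: hydrogen peroxide, OO
Why: Molybdate-catalysed peroxide oxidation of the sulfide should stop cleanly at the sulfone needed for the olefination (sulfide oxidation).

Step 4
Reactants: 2 2-deoxy-3,4-O-isopropylidene-D-erythro-pentopyranose; 6 1-phenyl-5-(propylsulfonyl)-1H-tetrazole
Product: 8 [(4R,5S)-2,2-dimethyl-5-[(2E)-pent-2-en-1-yl]-1,3-dioxolan-4-yl]methanol, via potassium sulfonyl carbanion 7 (not isolated)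
Conditions: 6 (2.2 equiv), KN(SiMe3)2 (2.1 equiv), DME, −60 °C; then 2, −60 °C to rt
Reagents that add atoms: none
Why: Julia–Kocienski olefination: one equivalent of the metalated sulfone deprotonates the lactol, which opens to the alkoxy aldehyde, a second equivalent adds, and Smiles transfer of the tetrazole followed by loss of SO2 and tetrazololate gives the alkene, whose E geometry (C12=C13) follows from the anti-selective addition of the potassium derivative in DME; C9 and C10 are not touched.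

Step 5
Reactants: 8 [(4R,5S)-2,2-dimethyl-5-[(2E)-pent-2-en-1-yl]-1,3-dioxolan-4-yl]methanol
Product: 9 (1S,3E)-1-[(4R)-2,2-dimethyl-1,3-dioxolan-4-yl]hex-3-en-1-ol
Conditions: CSA (cat.), acetone, rt
Reagents that add atoms: none
Why: Acid-catalysed acetal migration under thermodynamic control should move the ketal from the strained cis-4,5-disubstituted dioxolane to the terminal C8/C9 diol, freeing the C10 hydroxyl without breaking a C–O bond at a stereocentre.

Step 6
Reactants: 9 (1S,3E)-1-[(4R)-2,2-dimethyl-1,3-dioxolan-4-yl]hex-3-en-1-ol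
Product: 10 (4R)-4-[(1S,3E)-1-[(4-methoxybenzyl)oxy]hex-3-en-1-yl]-2,2-dimethyl-1,3-dioxolane
Conditions: NaH, PMBCl, Bu4NI (cat.), THF/DMF, 0 °C to rt
Reagents that add atoms: 4-methoxybenzyl chloride, COc1ccc(CCl)cc1
Why: Williamson etherification of the only free hydroxyl (C10) installs the group that is later exchanged for bromide.

Step 7
Reactants: 10 (4R)-4-[(1S,3E)-1-[(4-methoxybenzyl)oxy]hex-3-en-1-yl]-2,2-dimethyl-1,3-dioxolane
Product: 11 (2R,3S,5E)-3-[(4-methoxybenzyl)oxy]oct-5-ene-1,2-diol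
Conditions: AcOH/H2O, 40 °C
Reagents that add atoms: none
Why: Mild aqueous acid hydrolyses the dioxolane (acetal hydrolysis) while the PMB ether and the alkene are inert.

Step 8
Reactants: 11 (2R,3S,5E)-3-[(4-methoxybenzyl)oxy]oct-5-ene-1,2-diol
Product: 13 (2R)-2-[(1S,3E)-1-[(4-methoxybenzyl)oxy]hex-3-en-1-yl]oxirane, via primary tosylate 12 (not isolated)
Conditions: NaH, 1-(p-toluenesulfonyl)imidazole, THF, 0 °C to rt
Reagents that add atoms: none
Why: One-pot diol-to-epoxide conversion: the primary alkoxide is sulfonylated selectively and the neighbouring C9 alkoxide displaces the tosylate (3-exo-tet Williamson closure), so C9 keeps its configuration because its C–O bond is never broken.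

Step 9
Reactants: 13 (2R)-2-[(1S,3E)-1-[(4-methoxybenzyl)oxy]hex-3-en-1-yl]oxirane; 14 1,3-dithiane
Product: 16 (2R,3S,5E)-1-(1,3-dithian-2-yl)-3-[(4-methoxybenzyl)oxy]oct-5-en-2-ol, via 2-lithio-1,3-dithiane 15 (not isolated)
Conditions: 14, n-BuLi, THF, −30 °C; then 13, DMPU, −30 to 0 °C
Reagents that add atoms: none
Why: Epoxide opening by the dithiane anion (Corey–Seebach umpolung) at the unhindered terminal carbon C8 brings in C7 at the aldehyde oxidation level and frees the C9 hydroxyl alone.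

Step 10
Reactants: 16 (2R,3S,5E)-1-(1,3-dithian-2-yl)-3-[(4-methoxybenzyl)oxy]oct-5-en-2-ol; 17 ethyl propiolate
Product: 18 ethyl (2E)-3-{[(2R,3S,5E)-1-(1,3-dithian-2-yl)-3-[(4-methoxybenzyl)oxy]oct-5-en-2-yl]oxy}prop-2-enoate
Conditions: N-methylmorpholine, CH2Cl2, rt
Reagents that add atoms: none
Why: Tertiary-amine-catalysed oxa-Michael addition of the C9 alcohol to the propiolate should give the β-alkoxyacrylate as the E isomer, the geometry the cyclisation requires.

Step 11
Reactants: 18 ethyl (2E)-3-{[(2R,3S,5E)-1-(1,3-dithian-2-yl)-3-[(4-methoxybenzyl)oxy]oct-5-en-2-yl]oxy}prop-2-enoate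
Product: 19 ethyl (2E)-3-{[(3R,4S,6E)-4-[(4-methoxybenzyl)oxy]-1-oxonon-6-en-3-yl]oxy}prop-2-enoate (aldehyde precursor)
Conditions: MeI, NaHCO3, MeCN/H2O, rt; crude aldehyde used at once
Reagents that add atoms: water, O
Why: Alkylative dithioacetal hydrolysis: S-methylation makes sulfur a leaving group and buffered water delivers the aldehyde under conditions too mild to expel the acrylate oxygen by β-elimination, which is why the aldehyde is unmasked last and not stored.

Step 12
Reactants: 19 ethyl (2E)-3-{[(3R,4S,6E)-4-[(4-methoxybenzyl)oxy]-1-oxonon-6-en-3-yl]oxy}prop-2-enoate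
Product: 20 ethyl 2-[(2R,3S,5R)-3-hydroxy-5-[(1S,3E)-1-[(4-methoxybenzyl)oxy]hex-3-en-1-yl]oxolan-2-yl]acetate
Conditions: SmI2 (0.1 M in THF), MeOH, THF, 0 °C
Reagents that add atoms: none
Why: SmI2 transfers one electron to the C7 aldehyde and the resulting samarium ketyl adds to C6, the β-carbon of the alkoxyacrylate; a second electron turns the α-ester radical into a samarium enolate that methanol protonates. The closest known reaction type is the samarium-mediated reductive cyclisation of aldehydes onto β-alkoxyacrylates, which gives hydroxy cyclic ethers. The oxolane (O, C6, C7, C8, C9) closes in the 5-exo-trig mode through the new C6–C7 bond. C6 is set by the C9 stereocentre, whose side chain sits pseudo-equatorial in the envelope-like transition state so that the new C5 arm comes out cis to C10 across the ring oxygen, and C7 is set by samarium bridging the ketyl oxygen and the ester carbonyl of the s-trans E-acrylate, an arrangement that should leave the hydroxyl trans to the C5 arm. The step needs 2,5-cis selectivity, secured by the C9 substituent and the fixed E geometry of the acceptor, and chemoselectivity, secured because the aldehyde is the most easily reduced group, the unactivated C12=C13 alkene is a poor radical acceptor whose 6-exo closure cannot compete, and HMPA is left out so that ester, acrylate and PMB ether are not reduced. Should the C7 alcohol form cis instead, it would lactonise onto the ester and could be taken on without the later inversion.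

Step 13
Reactants: 20 ethyl 2-[(2R,3S,5R)-3-hydroxy-5-[(1S,3E)-1-[(4-methoxybenzyl)oxy]hex-3-en-1-yl]oxolan-2-yl]acetate
Product: 21 ethyl 2-[(2R,3S,5R)-3-[(tert-butyldimethylsilyl)oxy]-5-[(1S,3E)-1-[(4-methoxybenzyl)oxy]hex-3-en-1-yl]oxolan-2-yl]acetate
Conditions: TBSOTf, 2,6-lutidine, CH2Cl2, −78 to 0 °C
Reagents that add atoms: tert-butyldimethylsilyl trifluoromethanesulfonate, CC(C)(C)[Si](C)(C)OS(=O)(=O)C(F)(F)F
Why: Silyl ether protection of the secondary C7 hydroxyl shields it from the hydride and chromium steps and is removed later together with the alkynyl silyl group.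

Step 14
Reactants: 21 ethyl 2-[(2R,3S,5R)-3-[(tert-butyldimethylsilyl)oxy]-5-[(1S,3E)-1-[(4-methoxybenzyl)oxy]hex-3-en-1-yl]oxolan-2-yl]acetate
Product: 22 2-[(2R,3S,5R)-3-[(tert-butyldimethylsilyl)oxy]-5-[(1S,3E)-1-[(4-methoxybenzyl)oxy]hex-3-en-1-yl]oxolan-2-yl]acetaldehyde
Conditions: i-Bu2AlH, CH2Cl2, −78 °C; aq. potassium sodium tartrate (KNaC4H4O6)
Reagents that add atoms: none
Why: Partial ester reduction: at low temperature the aluminium hemiacetal, stabilised by chelation to the ring oxygen, should survive until work-up and then release the C4 aldehyde.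

Step 15
Reactants: 22 2-[(2R,3S,5R)-3-[(tert-butyldimethylsilyl)oxy]-5-[(1S,3E)-1-[(4-methoxybenzyl)oxy]hex-3-en-1-yl]oxolan-2-yl]acetaldehyde
Product: 23 tert-butyl{[(2R,3S,5R)-2-[(2E)-3-iodoprop-2-en-1-yl]-5-[(1S,3E)-1-[(4-methoxybenzyl)oxy]hex-3-en-1-yl]oxolan-3-yl]oxy}dimethylsilane
Conditions: CrCl2, CHI3, THF/1,4-dioxane, 0 °C to rt
Reagents that add atoms: iodoform, IC(I)I
Why: Takai iodo-olefination: the geminal dichromium species formed from iodoform and divalent chromium adds to the aldehyde and eliminates to the E-vinyl iodide, which sets the C3=C4 geometry.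

Step 16
Reactants: 23 tert-butyl{[(2R,3S,5R)-2-[(2E)-3-iodoprop-2-en-1-yl]-5-[(1S,3E)-1-[(4-methoxybenzyl)oxy]hex-3-en-1-yl]oxolan-3-yl]oxy}dimethylsilane
Product: 24 tert-butyl{[(2R,3S,5R)-5-[(1S,3E)-1-[(4-methoxybenzyl)oxy]hex-3-en-1-yl]-2-[(2E)-5-(trimethylsilyl)pent-2-en-4-yn-1-yl]oxolan-3-yl]oxy}dimethylsilane
Conditions: Me3SiC≡CH, Pd(PPh3)4 (cat.), CuI (cat.), i-Pr2NH, THF, rt
Reagents that add atoms: ethynyltrimethylsilane, C#C[Si](C)(C)C
Why: Sonogashira coupling of the vinyl iodide with the silylacetylene proceeds with retention of the E geometry and completes the C1–C5 enyne carbon chain.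

Step 17
Reactants: 24 tert-butyl{[(2R,3S,5R)-5-[(1S,3E)-1-[(4-methoxybenzyl)oxy]hex-3-en-1-yl]-2-[(2E)-5-(trimethylsilyl)pent-2-en-4-yn-1-yl]oxolan-3-yl]oxy}dimethylsilane
Product: 25 (2R,3S,5R)-5-[(1S,3E)-1-[(4-methoxybenzyl)oxy]hex-3-en-1-yl]-2-[(2E)-pent-2-en-4-yn-1-yl]oxolan-3-ol
Conditions: Bu4NF, THF, 0 °C to rt
Reagents that add atoms: none
Why: Fluoride-induced desilylation removes the C7 silyl ether and the alkynyl silyl group in one operation, at a stage where neither the acetate nor the bromide is yet present.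

Step 18
Reactants: 25 (2R,3S,5R)-5-[(1S,3E)-1-[(4-methoxybenzyl)oxy]hex-3-en-1-yl]-2-[(2E)-pent-2-en-4-yn-1-yl]oxolan-3-ol
Product: 26 (2R,3R,5R)-5-[(1S,3E)-1-[(4-methoxybenzyl)oxy]hex-3-en-1-yl]-2-[(2E)-pent-2-en-4-yn-1-yl]oxolan-3-yl acetate
Conditions: AcOH, PPh3, DIAD, toluene, 0 °C to rt
Reagents that add atoms: acetic acid, CC(=O)O
Why: Mitsunobu esterification: acetate displaces the C7 oxyphosphonium group with inversion (SN2), which places the acetate cis to both ring substituents as in the target.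

Step 19
Reactants: 26 (2R,3R,5R)-5-[(1S,3E)-1-[(4-methoxybenzyl)oxy]hex-3-en-1-yl]-2-[(2E)-pent-2-en-4-yn-1-yl]oxolan-3-yl acetate
Product: 27 (2R,3R,5R)-5-[(1S,3E)-1-hydroxyhex-3-en-1-yl]-2-[(2E)-pent-2-en-4-yn-1-yl]oxolan-3-yl acetate
Conditions: DDQ, CH2Cl2/pH 7 buffer, 0 °C to rt
Reagents that add atoms: none
Why: Oxidative PMB cleavage by DDQ through the benzylic oxocarbenium ion frees the C10 hydroxyl while acetate, enyne and the isolated alkene stay intact.

Step 20
Reactants: 27 (2R,3R,5R)-5-[(1S,3E)-1-hydroxyhex-3-en-1-yl]-2-[(2E)-pent-2-en-4-yn-1-yl]oxolan-3-yl acetate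
Product: 28 trans-kumausyne ((2R,3R,5R)-5-[(1R,3E)-1-bromohex-3-en-1-yl]-2-[(2E)-pent-2-en-4-yn-1-yl]oxolan-3-yl acetate)
Conditions: CBr4, P(n-C8H17)3, toluene, 70 °C
Reagents that add atoms: tetrabromomethane, BrC(Br)(Br)Br
Why: Appel bromination: bromide displaces the C10 alkoxyphosphonium group with inversion (SN2), turning the (S)-carbinol derived from the sugar into the (R)-bromide of the target.

**Compound list**

1 | 2-deoxy-D-ribose, (3S,4R)-3,4,5-trihydroxypentanal | O=CC[C@H](O)[C@H](O)CO | starting material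
2 | 2-deoxy-3,4-O-isopropylidene-D-erythro-pentopyranose (anomer mixture) | OC1C[C@@H]2OC(C)(C)O[C@@H]2CO1 | intermediate
3 | 1-phenyl-1H-tetrazole-5-thiol | Sc1nnnn1-c2ccccc2 | starting material
4 | 1-bromopropane | CCCBr | starting material
5 | 1-phenyl-5-(propylsulfanyl)-1H-tetrazole | CCCSc1nnnn1-c2ccccc2 | intermediate
6 | 1-phenyl-5-(propylsulfonyl)-1H-tetrazole | CCCS(=O)(=O)c1nnnn1-c2ccccc2 | intermediate
7 | potassium 1-[(1-phenyl-1H-tetrazol-5-yl)sulfonyl]propan-1-ide (not isolated) | CC[CH-]S(=O)(=O)c1nnnn1-c2ccccc2.[K+] | intermediate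
8 | [(4R,5S)-2,2-dimethyl-5-[(2E)-pent-2-en-1-yl]-1,3-dioxolan-4-yl]methanol | CC/C=C/C[C@@H]1OC(C)(C)O[C@@H]1CO | intermediate
9 | (1S,3E)-1-[(4R)-2,2-dimethyl-1,3-dioxolan-4-yl]hex-3-en-1-ol | CC/C=C/C[C@H](O)[C@H]1COC(C)(C)O1 | intermediate
10 | (4R)-4-[(1S,3E)-1-[(4-methoxybenzyl)oxy]hex-3-en-1-yl]-2,2-dimethyl-1,3-dioxolane | CC/C=C/C[C@H](OCc1ccc(OC)cc1)[C@H]2COC(C)(C)O2 | intermediate
11 | (2R,3S,5E)-3-[(4-methoxybenzyl)oxy]oct-5-ene-1,2-diol | CC/C=C/C[C@H](OCc1ccc(OC)cc1)[C@H](O)CO | intermediate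
12 | (2R,3S,5E)-2-hydroxy-3-[(4-methoxybenzyl)oxy]oct-5-en-1-yl 4-methylbenzenesulfonate (present as its sodium alkoxide; not isolated) | CC/C=C/C[C@H](OCc1ccc(OC)cc1)[C@H](O)COS(=O)(=O)c2ccc(C)cc2 | intermediate
13 | (2R)-2-[(1S,3E)-1-[(4-methoxybenzyl)oxy]hex-3-en-1-yl]oxirane | CC/C=C/C[C@H](OCc1ccc(OC)cc1)[C@H]2CO2 | intermediate
14 | 1,3-dithiane | C1CSCSC1 | starting material
15 | 2-lithio-1,3-dithiane (not isolated) | [Li]C1SCCCS1 | intermediate
16 | (2R,3S,5E)-1-(1,3-dithian-2-yl)-3-[(4-methoxybenzyl)oxy]oct-5-en-2-ol | CC/C=C/C[C@H](OCc1ccc(OC)cc1)[C@H](O)CC2SCCCS2 | intermediate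
17 | ethyl propiolate | C#CC(=O)OCC | starting material
18 | ethyl (2E)-3-{[(2R,3S,5E)-1-(1,3-dithian-2-yl)-3-[(4-methoxybenzyl)oxy]oct-5-en-2-yl]oxy}prop-2-enoate | CC/C=C/C[C@H](OCc1ccc(OC)cc1)[C@H](O/C=C/C(=O)OCC)CC2SCCCS2 | intermediate
19 | ethyl (2E)-3-{[(3R,4S,6E)-4-[(4-methoxybenzyl)oxy]-1-oxonon-6-en-3-yl]oxy}prop-2-enoate | O=CC[C@@H](O/C=C/C(=O)OCC)[C@@H](OCc1ccc(OC)cc1)C/C=C/CC | intermediate
20 | ethyl 2-[(2R,3S,5R)-3-hydroxy-5-[(1S,3E)-1-[(4-methoxybenzyl)oxy]hex-3-en-1-yl]oxolan-2-yl]acetate | CCOC(=O)C[C@H]1O[C@@H]([C@@H](OCc2ccc(OC)cc2)C/C=C/CC)C[C@@H]1O | intermediate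
21 | ethyl 2-[(2R,3S,5R)-3-[(tert-butyldimethylsilyl)oxy]-5-[(1S,3E)-1-[(4-methoxybenzyl)oxy]hex-3-en-1-yl]oxolan-2-yl]acetate | CCOC(=O)C[C@H]1O[C@@H]([C@@H](OCc2ccc(OC)cc2)C/C=C/CC)C[C@@H]1O[Si](C)(C)C(C)(C)C | intermediate
22 | 2-[(2R,3S,5R)-3-[(tert-butyldimethylsilyl)oxy]-5-[(1S,3E)-1-[(4-methoxybenzyl)oxy]hex-3-en-1-yl]oxolan-2-yl]acetaldehyde | O=CC[C@H]1O[C@@H]([C@@H](OCc2ccc(OC)cc2)C/C=C/CC)C[C@@H]1O[Si](C)(C)C(C)(C)C | intermediate
23 | tert-butyl{[(2R,3S,5R)-2-[(2E)-3-iodoprop-2-en-1-yl]-5-[(1S,3E)-1-[(4-methoxybenzyl)oxy]hex-3-en-1-yl]oxolan-3-yl]oxy}dimethylsilane | I/C=C/C[C@H]1O[C@@H]([C@@H](OCc2ccc(OC)cc2)C/C=C/CC)C[C@@H]1O[Si](C)(C)C(C)(C)C | intermediate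
24 | tert-butyl{[(2R,3S,5R)-5-[(1S,3E)-1-[(4-methoxybenzyl)oxy]hex-3-en-1-yl]-2-[(2E)-5-(trimethylsilyl)pent-2-en-4-yn-1-yl]oxolan-3-yl]oxy}dimethylsilane | C[Si](C)(C)C#C/C=C/C[C@H]1O[C@@H]([C@@H](OCc2ccc(OC)cc2)C/C=C/CC)C[C@@H]1O[Si](C)(C)C(C)(C)C | intermediate
25 | (2R,3S,5R)-5-[(1S,3E)-1-[(4-methoxybenzyl)oxy]hex-3-en-1-yl]-2-[(2E)-pent-2-en-4-yn-1-yl]oxolan-3-ol | C#C/C=C/C[C@H]1O[C@@H]([C@@H](OCc2ccc(OC)cc2)C/C=C/CC)C[C@@H]1O | intermediate
26 | (2R,3R,5R)-5-[(1S,3E)-1-[(4-methoxybenzyl)oxy]hex-3-en-1-yl]-2-[(2E)-pent-2-en-4-yn-1-yl]oxolan-3-yl acetate | C#C/C=C/C[C@H]1O[C@@H]([C@@H](OCc2ccc(OC)cc2)C/C=C/CC)C[C@H]1OC(C)=O | intermediate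
27 | (2R,3R,5R)-5-[(1S,3E)-1-hydroxyhex-3-en-1-yl]-2-[(2E)-pent-2-en-4-yn-1-yl]oxolan-3-yl acetate | C#C/C=C/C[C@H]1O[C@@H]([C@@H](O)C/C=C/CC)C[C@H]1OC(C)=O | intermediate
28 | trans-kumausyne ((2R,3R,5R)-5-[(1R,3E)-1-bromohex-3-en-1-yl]-2-[(2E)-pent-2-en-4-yn-1-yl]oxolan-3-yl acetate) | C#C/C=C/C[C@H]1O[C@@H]([C@H](Br)C/C=C/CC)C[C@H]1OC(C)=O | target

**Step count**

Total step count: 20.
Longest linear sequence: 19 steps (steps 2, 3 and 4 to 20, counted from 1-phenyl-1H-tetrazole-5-thiol). The line from 2-deoxy-D-ribose (step 1, then steps 4 to 20) is one step shorter.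

**Steps most likely to fail**

Step 12 (ketyl closure). The enolisable aldehyde may lose the acrylate oxygen by β-elimination before electron transfer. Simple reduction or pinacol coupling of the ketyl may outrun ring closure. Facial control at C6 or C7 may be incomplete. The fallback replaces the ketyl by an acyl radical and sets C7 afterwards by hydride delivery; it sets out from aldehyde 19 and comes back at acetate 26, so it also bypasses the C7 inversion of step 18. Pinnick oxidation (NaClO2, NaH2PO4, 2-methyl-2-butene, t-BuOH/H2O) should give the carboxylic acid F1. Treatment with PhSeSePh and PBu3 should convert it into the Se-phenyl selenoester F2. With (Me3Si)3SiH and Et3B/air at rt the acyl radical should close 5-exo onto the alkoxyacrylate, a known route to cis-2,5-disubstituted oxolan-3-ones, giving the keto ester F3. LiBH(s-Bu)3 at −78 °C should deliver hydride anti to both ring substituents and give the all-cis hydroxy ester F4. Excess i-Bu2AlH at −78 °C should reduce the ester to the aldehyde level, which the cis C7 hydroxyl captures as the bicyclic lactol F5. Takai olefination (CrCl2, CHI3) of the open-chain aldehyde in equilibrium with the lactol should give the hydroxy vinyl iodide F6. Acetylation (Ac2O, pyridine, DMAP) should give the acetoxy vinyl iodide F7, and Stille coupling with tributyl(ethynyl)stannane and Pd(PPh3)4 should deliver 26.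

Step 20 (bromination at C10). The activated C10 oxygen may ionise with participation of the ring oxygen, leading to retention or ring expansion. E2 elimination toward the allylic C11 hydrogens may also compete with substitution. The fallback separates activation from displacement; it sets out from alcohol 27 and comes back at the target 28. Chloromethanesulfonyl chloride and 2,6-lutidine in CH2Cl2 at 0 °C should give the chloromethanesulfonate F8, a strongly activated but isolable sulfonate. Bu4NBr in toluene at moderate temperature should then displace it by SN2 with inversion.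

Step 4 (Julia–Kocienski olefination of the lactol). The aldehyde is available only through lactol opening, so conversion may stall while the sulfonyl anion is consumed as a base. The E/Z selectivity may also be eroded by the free alkoxide. The fallback builds the E-alkene by alkyne reduction; it sets out from lactol 2 and comes back at alcohol 8. Seyferth–Gilbert homologation with dimethyl (1-diazo-2-oxopropyl)phosphonate and K2CO3 in MeOH should give the terminal alkyne F9. Its dianion (n-BuLi, THF/DMPU) should be C-ethylated by EtI to the internal alkyne F10. Dissolving-metal reduction (Na, liquid NH3, THF) should add hydrogen anti and give 8 as the E isomer only.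

Further compounds
F1 | step 12 | (3R,4S,6E)-3-{[(1E)-3-ethoxy-3-oxoprop-1-en-1-yl]oxy}-4-[(4-methoxybenzyl)oxy]non-6-enoic acid | OC(=O)C[C@@H](O/C=C/C(=O)OCC)[C@@H](OCc1ccc(OC)cc1)C/C=C/CC
F2 | step 12 | Se-phenyl (3R,4S,6E)-3-{[(1E)-3-ethoxy-3-oxoprop-1-en-1-yl]oxy}-4-[(4-methoxybenzyl)oxy]non-6-eneselenoate | O=C([Se]c1ccccc1)C[C@@H](O/C=C/C(=O)OCC)[C@@H](OCc2ccc(OC)cc2)C/C=C/CC
F3 | step 12 | ethyl 2-[(2R,5R)-5-[(1S,3E)-1-[(4-methoxybenzyl)oxy]hex-3-en-1-yl]-3-oxooxolan-2-yl]acetate | CCOC(=O)C[C@H]1O[C@@H]([C@@H](OCc2ccc(OC)cc2)C/C=C/CC)CC1=O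
F4 | step 12 | ethyl 2-[(2R,3R,5R)-3-hydroxy-5-[(1S,3E)-1-[(4-methoxybenzyl)oxy]hex-3-en-1-yl]oxolan-2-yl]acetate | CCOC(=O)C[C@H]1O[C@@H]([C@@H](OCc2ccc(OC)cc2)C/C=C/CC)C[C@H]1O
F5 | step 12 | (3aR,5R,6aR)-5-[(1S,3E)-1-[(4-methoxybenzyl)oxy]hex-3-en-1-yl]hexahydrofuro[3,2-b]furan-2-ol (anomer mixture) | OC1C[C@H]2O[C@@H]([C@@H](OCc3ccc(OC)cc3)C/C=C/CC)C[C@H]2O1
F6 | step 12 | (2R,3R,5R)-2-[(2E)-3-iodoprop-2-en-1-yl]-5-[(1S,3E)-1-[(4-methoxybenzyl)oxy]hex-3-en-1-yl]oxolan-3-ol | I/C=C/C[C@H]1O[C@@H]([C@@H](OCc2ccc(OC)cc2)C/C=C/CC)C[C@H]1O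
F7 | step 12 | (2R,3R,5R)-2-[(2E)-3-iodoprop-2-en-1-yl]-5-[(1S,3E)-1-[(4-methoxybenzyl)oxy]hex-3-en-1-yl]oxolan-3-yl acetate | I/C=C/C[C@H]1O[C@@H]([C@@H](OCc2ccc(OC)cc2)C/C=C/CC)C[C@H]1OC(C)=O
F8 | step 20 | (2R,3R,5R)-5-[(1S,3E)-1-{[(chloromethyl)sulfonyl]oxy}hex-3-en-1-yl]-2-[(2E)-pent-2-en-4-yn-1-yl]oxolan-3-yl acetate | C#C/C=C/C[C@H]1O[C@@H]([C@@H](OS(=O)(=O)CCl)C/C=C/CC)C[C@H]1OC(C)=O
F9 | step 4 | [(4R,5S)-2,2-dimethyl-5-(prop-2-yn-1-yl)-1,3-dioxolan-4-yl]methanol | C#CC[C@@H]1OC(C)(C)O[C@@H]1CO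
F10 | step 4 | [(4R,5S)-2,2-dimethyl-5-(pent-2-yn-1-yl)-1,3-dioxolan-4-yl]methanol | CCC#CC[C@@H]1OC(C)(C)O[C@@H]1CO
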